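**Retrosynthetic overview**

1. The last bonds to be made are the four aryl ester C–O bonds of the central ring: target ⇐ bis-silyl tetraester ⇐ outer-silylated leuco-atromentin tetraol + four equivalents of the (Z)-epoxy carboxylate, activated as a mixed anhydride.
2. The strategy rests on the acyl chain: C1 (ester carbonyl), the Z C2=C3 bond, the oxirane ring (C4, C5 and their shared O) and the C6 methyl coincide with C1–C6 of the 2,3-unsaturated 1,5-lactone of L-rhamnose. Its pyranone ring holds C2=C3 cis and carries oxygen on C4 and C5 in the erythro relationship.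
3. Key disconnection: the oxirane O–C4 bond. Hydroxide opens the 4-O-mesyl lactone, and the freed C5 alkoxide displaces the C4 mesylate with inversion (pyranone ring opened, oxirane ring closed).
4. The mesyl lactone comes from di-O-acetyl-L-rhamnal by Ferrier glycosidation, deacetylation, mesylation and peracid oxidation of the anomeric acetal. The core comes from bromanil by methoxide substitution, twofold Suzuki coupling (two equivalents of the boronic acid), demethylation, outer silylation and quinone hydrogenation.
5. Ring order: the outer arene rings are joined to the quinone ring (step 7), the quinone ring is aromatised (step 10), and the oxirane ring is closed in step 5, before the four esterifications.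

Key step: step 5

Remark: the Ferrier glycosidation should give mainly the α-glycoside. The glycosides are drawn and named as the α-anomer; any β-anomer is carried along, because the anomeric centre becomes the lactone carbonyl in step 4. The freeze-dried product of step 5 holds one equivalent of sodium methanesulfonate, which is inert in step 11 and is filtered off there with the NaCl.

**Route**

Step 1
Reactants: 1 3,4-di-O-acetyl-L-rhamnal
Product: 2 ethyl 4-O-acetyl-2,3,6-trideoxy-α-L-erythro-hex-2-enopyranoside
Conditions: EtOH, BF3·OEt2 (cat.), CH2Cl2, 0 °C to rt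
Reagents that add atoms: ethanol, CCO
Why: Ferrier rearrangement: BF3 ionises the allylic C3 acetate to an allyl oxocarbenium ion that ethanol captures at C1 with shift of the alkene to C2=C3, the new anomeric centre being set mainly α by the anomeric effect (it is erased again in step 4), while C4 and C5 are untouched.

Step 2
Reactants: 2 ethyl 4-O-acetyl-2,3,6-trideoxy-α-L-erythro-hex-2-enopyranoside
Product: 3 ethyl 2,3,6-trideoxy-α-L-erythro-hex-2-enopyranoside
Conditions: NaOMe (cat.), MeOH, rt; then NH4Cl
Reagents that add atoms: none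
Why: Zemplén transesterification: catalytic methoxide passes the acetyl group to methanol, the acetal and the isolated alkene are inert to base, and no stereocentre is touched.

Step 3
Reactants: 3 ethyl 2,3,6-trideoxy-α-L-erythro-hex-2-enopyranoside
Product: 4 ethyl 2,3,6-trideoxy-4-O-methanesulfonyl-α-L-erythro-hex-2-enopyranoside
Conditions: MsCl, Et3N, CH2Cl2, −20 °C
Reagents that add atoms: methanesulfonyl chloride, CS(=O)(=O)Cl
Why: O-Sulfonylation of the secondary allylic alcohol forms only an O–S bond, so C4 keeps its R configuration, and the low temperature together with the acetal carbon and ring oxygen flanking the allyl system should keep the mesylate from ionising.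

Step 4
Reactants: 4 ethyl 2,3,6-trideoxy-4-O-methanesulfonyl-α-L-erythro-hex-2-enopyranoside
Product: 5 (5R,6S)-6-methyl-2-oxo-5,6-dihydro-2H-pyran-5-yl methanesulfonate
Conditions: mCPBA, BF3·OEt2, CH2Cl2, −20 to 0 °C
Reagents that add atoms: 3-chloroperoxybenzoic acid (mCPBA), OOC(=O)c1cccc(Cl)c1
Why: Grieco-type peracid oxidation of a lactol ether: BF3 abstracts the ethoxy group, the peracid adds to C1 of the allyl oxocarbenium ion and the peroxy acetal collapses to the lactone carbonyl with loss of 3-chlorobenzoic acid, the mesylate and the C4 and C5 centres being spectators and the electron-poor alkene resisting epoxidation at this temperature.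

Step 5
Reactants: 5 (5R,6S)-6-methyl-2-oxo-5,6-dihydro-2H-pyran-5-yl methanesulfonate
Product: 6 sodium (2Z)-3-[(2S,3S)-3-methyloxiran-2-yl]prop-2-enoate
Conditions: NaOH (2.0 equiv), THF/H2O, 0 °C; freeze-dried
Reagents that add atoms: sodium hydroxide, [Na+].[OH-]
Why: Hydroxide adds to the lactone carbonyl (acyl-oxygen cleavage), which releases the C5 alkoxide and a carboxylate whose C2=C3 bond is Z because it was cis inside the six-membered ring; after rotation about C4–C5 the alkoxide attacks C4 anti to the mesylate and forms the O–C4 bond. The closest known reaction type is the alkaline conversion of sulfonyloxy lactones into epoxy carboxylates, that is, saponification followed by an intramolecular Williamson etherification as in halohydrin closure. The oxirane (C4, C5 and O) closes in the 3-exo-tet mode. C5 keeps its S configuration because its C–O bond is never broken, and C4 is inverted from R to S by the backside displacement, so the erythro C4/C5 pair of L-rhamnose should give the trans (2S,3S) oxirane. The step needs acyl attack to outrun loss of methanesulfonic acid from the intact lactone and conjugate addition of hydroxide, which fast addition to the δ-lactone carbonyl at 0 °C with only two equivalents of base should secure, and it needs the alkoxide to beat the carboxylate at C4, which its far higher nucleophilicity secures. The product is kept as its salt, since the free Z acid could add to its own oxirane.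

Step 6
Reactants: 7 bromanil (2,3,5,6-tetrabromo-1,4-benzoquinone)
Product: 8 2,5-dibromo-3,6-dimethoxy-1,4-benzoquinone
Conditions: NaOMe (2 equiv), MeOH, 0 °C to rt
Reagents that add atoms: sodium methoxide, C[O-].[Na+]
Why: Nucleophilic vinylic substitution (addition–elimination) of bromide by methoxide on the haloquinone; the first methoxy group turns its enone half into a vinylogous ester, so the second substitution goes to the carbon para to it and gives the 2,5-dibromo-3,6-dimethoxy pattern.

Step 7
Reactants: 8 2,5-dibromo-3,6-dimethoxy-1,4-benzoquinone; 9 4-methoxyphenylboronic acid (two equivalents are consumed, a small excess is used)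
Product: 10 2,5-dimethoxy-3,6-bis(4-methoxyphenyl)-1,4-benzoquinone
Conditions: Pd(PPh3)4 (cat.), K2CO3, 1,4-dioxane, 90 °C
Reagents that add atoms: 4-methoxyphenylboronic acid (second equivalent of 9), COc1ccc(B(O)O)cc1
Why: Twofold Suzuki–Miyaura coupling in which each of the two vinylic C–Br bonds of the electron-poor quinone undergoes oxidative addition readily and takes one 4-methoxyphenyl group from one molecule of 9, carbonate in dioxane transmetalating the aryl group without hydrolysing the methoxyquinone.

Step 8
Reactants: 10 2,5-dimethoxy-3,6-bis(4-methoxyphenyl)-1,4-benzoquinone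
Product: 11 atromentin (2,5-dihydroxy-3,6-bis(4-hydroxyphenyl)-1,4-benzoquinone)
Conditions: BBr3, CH2Cl2, −78 °C to rt; then H2O
Reagents that add atoms: none
Why: Lewis acid ether cleavage: BBr3 coordinates each methoxy oxygen and bromide removes the methyl group by SN2, which frees both phenols and both quinone hydroxyls and is tolerated by the quinone.

Step 9
Reactants: 11 atromentin
Product: 13 2,5-bis[4-(tert-butyldimethylsilyloxy)phenyl]-3,6-dihydroxy-1,4-benzoquinone, via tetrakis-TBS atromentin 12 (not isolated)
Conditions: TBSCl, imidazole, DMF, rt; then AcOH/THF/H2O, rt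
Reagents that add atoms: tert-butyldimethylsilyl chloride, CC(C)(C)[Si](C)(C)Cl
Why: Exhaustive silylation followed by selective solvolysis: the two silyl groups on the quinone oxygens are silyl esters of a vinylogous carboxylic acid and are hydrolysed by aqueous acetic acid, whereas the aryl silyl ethers are stable to it.

Step 10
Reactants: 13 2,5-bis[4-(tert-butyldimethylsilyloxy)phenyl]-3,6-dihydroxy-1,4-benzoquinone
Product: 14 4,4''-bis(tert-butyldimethylsilyloxy)-[1,1':4',1''-terphenyl]-2',3',5',6'-tetrol
Conditions: H2 (1 atm), 10% Pd/C, THF, rt; filtered under Ar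
Reagents that add atoms: none
Why: Catalytic hydrogenation of a quinone to its hydroquinone, which touches neither the arene rings nor the aryl silyl ethers; the air-sensitive tetraol solution is used at once in step 12.

Step 11
Reactants: 6 sodium (2Z)-3-[(2S,3S)-3-methyloxiran-2-yl]prop-2-enoate
Product: 15 (2Z)-3-[(2S,3S)-3-methyloxiran-2-yl]prop-2-enoic 2,4,6-trichlorobenzoic anhydride
Conditions: 2,4,6-trichlorobenzoyl chloride, THF, 0 °C to rt; filtered under Ar
Reagents that add atoms: 2,4,6-trichlorobenzoyl chloride, O=C(Cl)c1c(Cl)cc(Cl)cc1Cl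
Why: Mixed anhydride formation, the first stage of the Yamaguchi esterification: the carboxylate attacks the acid chloride and NaCl precipitates, so the free Z epoxy acid never forms and the stereocentres and the alkene are untouched.

Step 12
Reactants: 14 4,4''-bis(tert-butyldimethylsilyloxy)-[1,1':4',1''-terphenyl]-2',3',5',6'-tetrol; 15 (2Z)-3-[(2S,3S)-3-methyloxiran-2-yl]prop-2-enoic 2,4,6-trichlorobenzoic anhydride (four equivalents are consumed, about six are used)
Product: 16 4,4''-bis(tert-butyldimethylsilyloxy)-[1,1':4',1''-terphenyl]-2',3',5',6'-tetrayl tetrakis{(2Z)-3-[(2S,3S)-3-methyloxiran-2-yl]prop-2-enoate}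
Conditions: Et3N, DMAP (cat.), toluene/THF, 0 °C, Ar
Reagents that add atoms: mixed anhydride 15 (three further equivalents), C[C@@H]1O[C@H]1/C=C\C(=O)OC(=O)c1c(Cl)cc(Cl)cc1Cl
Why: Yamaguchi esterification: DMAP attacks the unhindered enoyl carbonyl of the anhydride (the trichlorobenzoyl carbonyl is shielded by its ortho chlorines) and the acylpyridinium ion acylates each of the four phenolic hydroxyls with one enoyl group from one molecule of 15, no stereocentre being involved and the low temperature limiting Z to E isomerisation.

Step 13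
Reactants: 16 bis-silyl tetraester
Product: 17 4,4''-dihydroxy-[1,1':4',1''-terphenyl]-2',3',5',6'-tetrayl tetrakis{(2Z)-3-[(2S,3S)-3-methyloxiran-2-yl]prop-2-enoate} (CNP0249571.1)
Conditions: HF·pyridine, pyridine, THF, 0 °C
Reagents that add atoms: none
Why: Fluoride-mediated desilylation driven by the strong Si–F bond; buffered HF·pyridine cleaves the aryl silyl ethers without forming basic phenoxide, so the aryl esters should stay in place, and the oxiranes, deactivated towards acid opening by the adjacent electron-poor alkene, should survive.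

**Compound list**

1 | 3,4-di-O-acetyl-L-rhamnal, (2S,3S,4S)-2-methyl-3,4-dihydro-2H-pyran-3,4-diyl diacetate | C[C@@H]1OC=C[C@H](OC(C)=O)[C@H]1OC(C)=O | starting material
2 | ethyl 4-O-acetyl-2,3,6-trideoxy-α-L-erythro-hex-2-enopyranoside, (2S,3R,6R)-6-ethoxy-2-methyl-3,6-dihydro-2H-pyran-3-yl acetate | C[C@@H]1O[C@@H](OCC)C=C[C@H]1OC(C)=O | intermediate
3 | ethyl 2,3,6-trideoxy-α-L-erythro-hex-2-enopyranoside, (2S,3R,6R)-6-ethoxy-2-methyl-3,6-dihydro-2H-pyran-3-ol | C[C@@H]1O[C@@H](OCC)C=C[C@H]1O | intermediate
4 | ethyl 2,3,6-trideoxy-4-O-methanesulfonyl-α-L-erythro-hex-2-enopyranoside | C[C@@H]1O[C@@H](OCC)C=C[C@H]1OS(C)(=O)=O | intermediate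
5 | (5R,6S)-6-methyl-2-oxo-5,6-dihydro-2H-pyran-5-yl methanesulfonate | C[C@@H]1OC(=O)C=C[C@H]1OS(C)(=O)=O | intermediate
6 | sodium (2Z)-3-[(2S,3S)-3-methyloxiran-2-yl]prop-2-enoate | C[C@@H]1O[C@H]1/C=C\C(=O)[O-].[Na+] | intermediate
7 | bromanil, 2,3,5,6-tetrabromo-1,4-benzoquinone | O=C1C(Br)=C(Br)C(=O)C(Br)=C1Br | starting material
8 | 2,5-dibromo-3,6-dimethoxy-1,4-benzoquinone | COC1=C(Br)C(=O)C(OC)=C(Br)C1=O | intermediate
9 | 4-methoxyphenylboronic acid | COc1ccc(B(O)O)cc1 | starting material
10 | 2,5-dimethoxy-3,6-bis(4-methoxyphenyl)-1,4-benzoquinone | COC1=C(c2ccc(OC)cc2)C(=O)C(OC)=C(c2ccc(OC)cc2)C1=O | intermediate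
11 | atromentin, 2,5-dihydroxy-3,6-bis(4-hydroxyphenyl)-1,4-benzoquinone | OC1=C(c2ccc(O)cc2)C(=O)C(O)=C(c2ccc(O)cc2)C1=O | intermediate
12 | tetrakis-TBS atromentin, 2,5-bis(tert-butyldimethylsilyloxy)-3,6-bis[4-(tert-butyldimethylsilyloxy)phenyl]-1,4-benzoquinone | CC(C)(C)[Si](C)(C)OC1=C(c2ccc(O[Si](C)(C)C(C)(C)C)cc2)C(=O)C(O[Si](C)(C)C(C)(C)C)=C(c2ccc(O[Si](C)(C)C(C)(C)C)cc2)C1=O | intermediate
13 | 2,5-bis[4-(tert-butyldimethylsilyloxy)phenyl]-3,6-dihydroxy-1,4-benzoquinone | OC1=C(c2ccc(O[Si](C)(C)C(C)(C)C)cc2)C(=O)C(O)=C(c2ccc(O[Si](C)(C)C(C)(C)C)cc2)C1=O | intermediate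
14 | 4,4''-bis(tert-butyldimethylsilyloxy)-[1,1':4',1''-terphenyl]-2',3',5',6'-tetrol | Oc1c(O)c(-c2ccc(O[Si](C)(C)C(C)(C)C)cc2)c(O)c(O)c1-c1ccc(O[Si](C)(C)C(C)(C)C)cc1 | intermediate
15 | (2Z)-3-[(2S,3S)-3-methyloxiran-2-yl]prop-2-enoic 2,4,6-trichlorobenzoic anhydride | C[C@@H]1O[C@H]1/C=C\C(=O)OC(=O)c1c(Cl)cc(Cl)cc1Cl | intermediate
16 | 4,4''-bis(tert-butyldimethylsilyloxy)-[1,1':4',1''-terphenyl]-2',3',5',6'-tetrayl tetrakis{(2Z)-3-[(2S,3S)-3-methyloxiran-2-yl]prop-2-enoate} | C[C@@H]1O[C@H]1/C=C\C(=O)Oc1c(OC(=O)/C=C\[C@@H]2O[C@H]2C)c(-c2ccc(O[Si](C)(C)C(C)(C)C)cc2)c(OC(=O)/C=C\[C@@H]2O[C@H]2C)c(OC(=O)/C=C\[C@@H]2O[C@H]2C)c1-c1ccc(O[Si](C)(C)C(C)(C)C)cc1 | intermediate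
17 | 4,4''-dihydroxy-[1,1':4',1''-terphenyl]-2',3',5',6'-tetrayl tetrakis{(2Z)-3-[(2S,3S)-3-methyloxiran-2-yl]prop-2-enoate} | C[C@@H]1O[C@H]1/C=C\C(=O)Oc1c(OC(=O)/C=C\[C@@H]2O[C@H]2C)c(-c2ccc(O)cc2)c(OC(=O)/C=C\[C@@H]2O[C@H]2C)c(OC(=O)/C=C\[C@@H]2O[C@H]2C)c1-c1ccc(O)cc1 | target

**Step count**

Total step count: 13.
Longest linear sequence: 8 steps (steps 1 to 5, then 11, 12 and 13, from compound 1). The core branch from bromanil runs over 7 steps (6 to 10, then 12 and 13).

**Steps most likely to fail**

Step 5 (key step). Base-induced loss of methanesulfonic acid from the still closed lactone, or conjugate addition of hydroxide, may compete with acyl cleavage. After ring opening the carboxylate may displace the mesylate in place of the alkoxide. The salt also cannot be purified on silica. The fallback sets out from mesylate 5 and comes back at salt 6. Mesylate 5 would be treated with K2CO3 in dry methanol at 0 °C, so that methoxide opens the lactone to a methyl ester, which cannot act as an internal nucleophile. The C5 alkoxide then closes the oxirane to give methyl (2Z)-3-[(2S,3S)-3-methyloxiran-2-yl]prop-2-enoate F1, a neutral compound that can be chromatographed and checked for alkene geometry. Saponification of F1 with one equivalent of NaOH in THF/H2O at 0 °C and freeze-drying would then give 6 free of sulfonate.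

Step 12 (fourfold esterification). The four crowded hydroxyls between the aryl groups may be acylated incompletely, and the tetraol may oxidise back to the quinone under basic conditions. Reversible conjugate addition of DMAP to the acylpyridinium ion may also scramble the Z geometry. The fallback sets out from salt 6 and comes back at tetraester 16. Salt 6 would be treated with pentafluorophenyl trifluoroacetate and pyridine in DMF at 0 °C to give the isolable active ester pentafluorophenyl (2Z)-3-[(2S,3S)-3-methyloxiran-2-yl]prop-2-enoate F2, purified on silica. Four equivalents of F2 (a small excess used) would then be combined with tetraol 14 and Cs2CO3 in degassed MeCN at 0 °C under argon. The phenoxide oxygens displace pentafluorophenoxide without any nucleophilic catalyst, which removes the isomerisation channel and gives 16.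

Step 13 (desilylation). HF may open the allylic oxiranes, and fluoride may strip or shift aryl ester groups once phenoxide-like species form. The fallback sets out from atromentin 11 and comes back at target 17, and replaces the silyl group by one that leaves without fluoride. Atromentin 11 would be silylated with Et3SiCl and imidazole in DMF to 2,5-bis(triethylsilyloxy)-3,6-bis[4-(triethylsilyloxy)phenyl]-1,4-benzoquinone F3, not isolated. Aqueous work-up at neutral pH would hydrolyse the two vinylogous silyl esters and leave 2,5-dihydroxy-3,6-bis[4-(triethylsilyloxy)phenyl]-1,4-benzoquinone F4. Hydrogenation over 10% Pd/C in THF would give 4,4''-bis(triethylsilyloxy)-[1,1':4',1''-terphenyl]-2',3',5',6'-tetrol F5. Acylation with four equivalents of anhydride 15 as in step 12 would give 4,4''-bis(triethylsilyloxy)-[1,1':4',1''-terphenyl]-2',3',5',6'-tetrayl tetrakis{(2Z)-3-[(2S,3S)-3-methyloxiran-2-yl]prop-2-enoate} F6. The aryl triethylsilyl ethers would then be removed with AcOH/THF/H2O at rt to give 17.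

**Further compounds**

F1 | step 5 | methyl (2Z)-3-[(2S,3S)-3-methyloxiran-2-yl]prop-2-enoate | C[C@@H]1O[C@H]1/C=C\C(=O)OC
F2 | step 12 | pentafluorophenyl (2Z)-3-[(2S,3S)-3-methyloxiran-2-yl]prop-2-enoate | C[C@@H]1O[C@H]1/C=C\C(=O)Oc1c(F)c(F)c(F)c(F)c1F
F3 | step 13 | 2,5-bis(triethylsilyloxy)-3,6-bis[4-(triethylsilyloxy)phenyl]-1,4-benzoquinone | CC[Si](CC)(CC)OC1=C(c2ccc(O[Si](CC)(CC)CC)cc2)C(=O)C(O[Si](CC)(CC)CC)=C(c2ccc(O[Si](CC)(CC)CC)cc2)C1=O
F4 | step 13 | 2,5-dihydroxy-3,6-bis[4-(triethylsilyloxy)phenyl]-1,4-benzoquinone | OC1=C(c2ccc(O[Si](CC)(CC)CC)cc2)C(=O)C(O)=C(c2ccc(O[Si](CC)(CC)CC)cc2)C1=O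
F5 | step 13 | 4,4''-bis(triethylsilyloxy)-[1,1':4',1''-terphenyl]-2',3',5',6'-tetrol | Oc1c(O)c(-c2ccc(O[Si](CC)(CC)CC)cc2)c(O)c(O)c1-c1ccc(O[Si](CC)(CC)CC)cc1
F6 | step 13 | 4,4''-bis(triethylsilyloxy)-[1,1':4',1''-terphenyl]-2',3',5',6'-tetrayl tetrakis{(2Z)-3-[(2S,3S)-3-methyloxiran-2-yl]prop-2-enoate} | C[C@@H]1O[C@H]1/C=C\C(=O)Oc1c(OC(=O)/C=C\[C@@H]2O[C@H]2C)c(-c2ccc(O[Si](CC)(CC)CC)cc2)c(OC(=O)/C=C\[C@@H]2O[C@H]2C)c(OC(=O)/C=C\[C@@H]2O[C@H]2C)c1-c1ccc(O[Si](CC)(CC)CC)cc1
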